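**Remark on the chemistry.** Methyl 4,6-O-benzylidene-α-D-glucopyranoside 1 (the benzylidene acetal of methyl α-D-glucopyranoside) is taken as a catalogue compound. Carbocycle atoms are numbered as in the target: C1 = CH–OMe, C2 = ring =CH, C3 = carbon bearing C7, C4/C5/C6 = oxygenated carbons. PMB = 4-methoxybenzyl.

## Retrosynthetic overview

- 22 ⇐ dibenzoate 21 ⇐ diol 19 ⇐ enoate 17: the C3–C7 bond and the C2=C3 double bond come from enol triflate 16 of ketone 14 by methoxycarbonylation.
- 14 ⇐ β-hydroxy ketone 13 ⇐ enol ether 10: the carbocycle, the only ring formed, is closed by a Ferrier carbocyclization that makes the C1–C2 bond.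
- Feature: the ring bond C1–C2 joins a carbinol carbon (C1, later CH–OMe) to the α-carbon of a C3 carbonyl. This aldol retron maps onto the anomeric carbon and the C6 methylene of a 6-deoxyhex-5-enopyranoside, and the oxygen triad C6/C5/C4 is C2/C3/C4 of a D-altropyranoside.
- 10 ⇐ 1 through the 2,3-anhydro-manno epoxide 3, trans-diaxial opening at C3 by 4-methoxybenzyl alkoxide (altro), O2 benzylation, reductive acetal opening to the O4 benzyl ether, iodination and elimination.

Key step: step 7

## Route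

Step 1
Reactants: 1 methyl 4,6-O-[(R)-benzylidene]-α-D-glucopyranoside
Product: 3 methyl 2,3-anhydro-4,6-O-[(R)-benzylidene]-α-D-mannopyranoside, via 2-O-tosylate 2 (not isolated)
Conditions: NaH, N-tosylimidazole, DMF, 0 °C to rt
Reagents that add atoms: none
Why: One-pot sulfonylation and intramolecular Williamson closure to the epoxide: the more acidic 2-OH next to the anomeric centre is tosylated selectively and the 3-alkoxide displaces the tosylate with inversion at C2, which puts the epoxide on the β face (manno).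

Step 2
Reactants: 3 methyl 2,3-anhydro-4,6-O-[(R)-benzylidene]-α-D-mannopyranoside; 4 4-methoxybenzyl alcohol
Product: 5 methyl 4,6-O-[(R)-benzylidene]-3-O-(4-methoxybenzyl)-α-D-altropyranoside
Conditions: 4, NaH, DMF, 90 °C
Reagents that add atoms: 4-methoxybenzyl alcohol 4, COc1ccc(CO)cc1
Why: Alkoxide opening of the epoxide under Fürst–Plattner control: in the chair locked by the trans-fused acetal only attack at C3 from the α face is trans-diaxial, so C3 is inverted to the altro configuration and O2 is left free.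

Step 3
Reactants: 5 methyl 4,6-O-[(R)-benzylidene]-3-O-(4-methoxybenzyl)-α-D-altropyranoside; 6 benzyl bromide
Product: 7 methyl 2-O-benzyl-4,6-O-[(R)-benzylidene]-3-O-(4-methoxybenzyl)-α-D-altropyranoside
Conditions: NaH, 6, Bu4NI (cat.), DMF, 0 °C to rt
Reagents that add atoms: benzyl bromide 6, BrCc1ccccc1
Why: Williamson etherification of the sodium alkoxide of the axial 2-OH with benzyl bromide under iodide catalysis touches no stereocentre.

Step 4
Reactants: 7 methyl 2-O-benzyl-4,6-O-[(R)-benzylidene]-3-O-(4-methoxybenzyl)-α-D-altropyranoside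
Product: 8 methyl 2,4-di-O-benzyl-3-O-(4-methoxybenzyl)-α-D-altropyranoside
Conditions: BH3·THF, Cu(OTf)2 (cat.), CH2Cl2, rt; MeOH
Reagents that add atoms: none
Why: Regioselective reductive opening of the 4,6-O-benzylidene acetal: the Lewis acid binds the less hindered O6, borane delivers hydride to the oxocarbenium carbon and the benzyl group stays on O4, while PMB and benzyl ethers are inert to borane at room temperature.

Step 5
Reactants: 8 methyl 2,4-di-O-benzyl-3-O-(4-methoxybenzyl)-α-D-altropyranoside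
Product: 9 methyl 2,4-di-O-benzyl-6-deoxy-6-iodo-3-O-(4-methoxybenzyl)-α-D-altropyranoside
Conditions: I2, PPh3, imidazole, toluene, 70 °C
Reagents that add atoms: iodine, II
Why: Appel-type iodination: the only free hydroxyl, the primary 6-OH, is activated as an alkoxyphosphonium ion and displaced by iodide in an SN2 step.

Step 6
Reactants: 9 methyl 2,4-di-O-benzyl-6-deoxy-6-iodo-3-O-(4-methoxybenzyl)-α-D-altropyranoside
Product: 10 methyl 2,4-di-O-benzyl-6-deoxy-3-O-(4-methoxybenzyl)-α-D-arabino-hex-5-enopyranoside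
Conditions: t-BuOK, THF, 0 °C to rt
Reagents that add atoms: none
Why: E2 dehydrohalogenation of the primary iodide by a hindered alkoxide removes H5 and gives the exocyclic enol ether, all other groups being base-stable ethers and the methyl glycoside.

Step 7
Reactants: 10 methyl 2,4-di-O-benzyl-6-deoxy-3-O-(4-methoxybenzyl)-α-D-arabino-hex-5-enopyranoside
Product: 13 (2S,3S,4R,5R)-2,4-bis(benzyloxy)-5-hydroxy-3-[(4-methoxybenzyl)oxy]cyclohexan-1-one, via mercurated hemiketal 11 (not isolated), via mercurio keto-aldehyde 12 (not isolated)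
Conditions: Hg(OCOCF3)2 (cat.), acetone/H2O 2:1, rt
Reagents that add atoms: water, O
Why: Ferrier carbocyclization: divalent mercury and water add across the exocyclic enol ether (Hg on sugar C6, OH on sugar C5) to give hemiketal 11, which opens and loses methanol to the α-mercurio keto-aldehyde 12, whose mercury enolate adds through carbon (sugar C6, ring C2) to the aldehyde (sugar C1, ring C1) and releases the mercury salt for the next turnover. The closest known reaction is the Hg(OCOCF3)2-catalysed conversion of benzylated 6-deoxyhex-5-enopyranosides into 2-deoxyinososes. The carbocycle closes by an intramolecular aldol addition in the 6-(enolendo)-exo-trig mode. The one new stereocentre, C1, is controlled by the ring: in the chair-like transition state C5–OPMB and C6–OBn are equatorial and the aldehyde oxygen is axial, so the hydroxyl should form trans to the C5 oxygen and cis to the C6 oxygen, as the target needs. This is the usual sense of the reaction, and once sugar C5 is trigonal the C2–C4 array of 10 is the mirror image of the galacto series, where that sense is well established. The step needs the enolate to form only at C2 and the β-hydroxy ketone to survive: the first is secured because the enolate arises by mercuration of the enol ether and not by deprotonation, the second by the near-neutral medium and ether-only protection.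

Step 8
Reactants: 13 (2S,3S,4R,5R)-2,4-bis(benzyloxy)-5-hydroxy-3-[(4-methoxybenzyl)oxy]cyclohexan-1-one
Product: 14 (2S,3S,4R,5R)-2,4-bis(benzyloxy)-5-methoxy-3-[(4-methoxybenzyl)oxy]cyclohexan-1-one
Conditions: Me3OBF4, 1,8-bis(dimethylamino)naphthalene, CH2Cl2, 0 °C to rt
Reagents that add atoms: trimethyloxonium tetrafluoroborate, C[O+](C)C.F[B-](F)(F)F
Why: O-Methylation with the oxonium salt buffered by proton sponge alkylates the neutral hydroxyl, so that no alkoxide or enolate forms, neither retro-aldol cleavage nor β-elimination of the β-hydroxy ketone is set off, and C1 keeps its configuration.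

Step 9
Reactants: 14 (2S,3S,4R,5R)-2,4-bis(benzyloxy)-5-methoxy-3-[(4-methoxybenzyl)oxy]cyclohexan-1-one
Product: 16 (3R,4R,5S,6S)-4,6-bis(benzyloxy)-3-methoxy-5-[(4-methoxybenzyl)oxy]cyclohex-1-en-1-yl trifluoromethanesulfonate, via potassium enolate 15 (not isolated)
Conditions: KN(SiMe3)2 added to 14 and PhNTf2, THF, −78 °C
Reagents that add atoms: N-phenylbis(trifluoromethanesulfonimide), O=S(=O)(N(c1ccccc1)S(=O)(=O)C(F)(F)F)C(F)(F)F
Why: Kinetic enolization and O-sulfonylation (enol triflate formation): the hindered amide takes the axial hydrogen of the C2 methylene and not the tertiary C4–H next to the benzyloxy group, and the triflimide already present traps enolate 15 at −78 °C before the C1 methoxide can leave by E1cB.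

Step 10
Reactants: 16 (3R,4R,5S,6S)-4,6-bis(benzyloxy)-3-methoxy-5-[(4-methoxybenzyl)oxy]cyclohex-1-en-1-yl trifluoromethanesulfonate
Product: 17 methyl (3R,4R,5R,6R)-4,6-bis(benzyloxy)-3-methoxy-5-[(4-methoxybenzyl)oxy]cyclohex-1-ene-1-carboxylate
Conditions: Pd(OAc)2 (cat.), PPh3, CO (1 atm), MeOH, Et3N, DMF, 50 °C
Reagents that add atoms: carbon monoxide, [C-]#[O+]; methanol, CO
Why: Palladium-catalysed methoxycarbonylation of an enol triflate: zerovalent palladium formed in situ inserts into the C3–O bond, CO insertion and methanolysis give the ester, and the position of the double bond is fixed by the triflate.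

Step 11
Reactants: 17 methyl (3R,4R,5R,6R)-4,6-bis(benzyloxy)-3-methoxy-5-[(4-methoxybenzyl)oxy]cyclohex-1-ene-1-carboxylate
Product: 18 methyl (3R,4S,5R,6R)-4,6-bis(benzyloxy)-5-hydroxy-3-methoxycyclohex-1-ene-1-carboxylate
Conditions: DDQ, CH2Cl2/pH 7 buffer, 0 °C
Reagents that add atoms: none
Why: Oxidative cleavage of the electron-rich PMB ether by DDQ (hydride abstraction, then hydrolysis of the oxocarbenium ion) leaves the benzyl ethers, the methyl ether and the electron-poor alkene untouched.

Step 12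
Reactants: 18 methyl (3R,4S,5R,6R)-4,6-bis(benzyloxy)-5-hydroxy-3-methoxycyclohex-1-ene-1-carboxylate
Product: 19 (1R,2R,5R,6S)-2,6-bis(benzyloxy)-3-(hydroxymethyl)-5-methoxycyclohex-3-en-1-ol
Conditions: i-Bu2AlH, CH2Cl2, −78 °C; aq. potassium sodium tartrate
Reagents that add atoms: none
Why: 1,2-Reduction of the conjugated ester by i-Bu2AlH at low temperature gives the allylic alcohol without conjugate reduction, the free C5 hydroxyl only consuming one more equivalent of hydride.

Step 13
Reactants: 19 (1R,2R,5R,6S)-2,6-bis(benzyloxy)-3-(hydroxymethyl)-5-methoxycyclohex-3-en-1-ol; 20 benzoyl chloride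
Product: 21 [(3R,4R,5R,6R)-5-(benzoyloxy)-4,6-bis(benzyloxy)-3-methoxycyclohex-1-en-1-yl]methyl benzoate
Conditions: 20, pyridine, DMAP (cat.), CH2Cl2, 0 °C to rt
Reagents that add atoms: benzoyl chloride 20, O=C(Cl)c1ccccc1
Why: DMAP-catalysed acylation benzoylates the primary allylic C7 hydroxyl and the secondary C5 hydroxyl, which are the only free hydroxyls, so no selectivity is needed.

Step 14
Reactants: 21 [(3R,4R,5R,6R)-5-(benzoyloxy)-4,6-bis(benzyloxy)-3-methoxycyclohex-1-en-1-yl]methyl benzoate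
Product: 22 [(3R,4R,5R,6R)-5-(benzoyloxy)-4,6-dihydroxy-3-methoxycyclohex-1-en-1-yl]methyl benzoate (target)
Conditions: BCl3, pentamethylbenzene, CH2Cl2, −78 °C; MeOH
Reagents that add atoms: none
Why: Lewis-acid debenzylation with BCl3 at −78 °C cleaves the two benzyl ethers with transfer of the benzyl cation to pentamethylbenzene, while the benzoates, the methyl ether and the trisubstituted alkene should not be attacked at this temperature and the absence of base prevents migration of the C5 benzoate.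

## Compound list

1 | methyl 4,6-O-[(R)-benzylidene]-α-D-glucopyranoside | CO[C@H]1O[C@@H]2CO[C@@H](c3ccccc3)O[C@H]2[C@H](O)[C@H]1O | starting material
2 | methyl 4,6-O-[(R)-benzylidene]-2-O-tosyl-α-D-glucopyranoside | CO[C@H]1O[C@@H]2CO[C@@H](c3ccccc3)O[C@H]2[C@H](O)[C@H]1OS(=O)(=O)c1ccc(C)cc1 | intermediate (not isolated)
3 | methyl 2,3-anhydro-4,6-O-[(R)-benzylidene]-α-D-mannopyranoside | CO[C@H]1O[C@@H]2CO[C@@H](c3ccccc3)O[C@H]2[C@@H]4O[C@H]14 | intermediate
4 | 4-methoxybenzyl alcohol | COc1ccc(CO)cc1 | starting material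
5 | methyl 4,6-O-[(R)-benzylidene]-3-O-(4-methoxybenzyl)-α-D-altropyranoside | CO[C@H]1O[C@@H]2CO[C@@H](c3ccccc3)O[C@H]2[C@@H](OCc4ccc(OC)cc4)[C@@H]1O | intermediate
6 | benzyl bromide | BrCc1ccccc1 | starting material
7 | methyl 2-O-benzyl-4,6-O-[(R)-benzylidene]-3-O-(4-methoxybenzyl)-α-D-altropyranoside | CO[C@H]1O[C@@H]2CO[C@@H](c3ccccc3)O[C@H]2[C@@H](OCc4ccc(OC)cc4)[C@@H]1OCc1ccccc1 | intermediate
8 | methyl 2,4-di-O-benzyl-3-O-(4-methoxybenzyl)-α-D-altropyranoside | CO[C@H]1O[C@H](CO)[C@@H](OCc2ccccc2)[C@@H](OCc2ccc(OC)cc2)[C@@H]1OCc1ccccc1 | intermediate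
9 | methyl 2,4-di-O-benzyl-6-deoxy-6-iodo-3-O-(4-methoxybenzyl)-α-D-altropyranoside | CO[C@H]1O[C@H](CI)[C@@H](OCc2ccccc2)[C@@H](OCc2ccc(OC)cc2)[C@@H]1OCc1ccccc1 | intermediate
10 | methyl 2,4-di-O-benzyl-6-deoxy-3-O-(4-methoxybenzyl)-α-D-arabino-hex-5-enopyranoside | CO[C@H]1OC(=C)[C@@H](OCc2ccccc2)[C@@H](OCc2ccc(OC)cc2)[C@@H]1OCc1ccccc1 | intermediate (key-step precursor)
11 | C5 hemiketal of 10 with a C6 trifluoroacetoxymercurio group (C5 configuration not defined) | CO[C@H]1OC(O)(C[Hg]OC(=O)C(F)(F)F)[C@@H](OCc2ccccc2)[C@@H](OCc2ccc(OC)cc2)[C@@H]1OCc1ccccc1 | intermediate (not isolated)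
12 | 2,4-di-O-benzyl-6-deoxy-3-O-(4-methoxybenzyl)-6-(trifluoroacetoxymercurio)-D-arabino-hexos-5-ulose, open chain | O=C[C@@H](OCc1ccccc1)[C@H](OCc1ccc(OC)cc1)[C@H](OCc1ccccc1)C(=O)C[Hg]OC(=O)C(F)(F)F | intermediate (not isolated)
13 | (2S,3S,4R,5R)-2,4-bis(benzyloxy)-5-hydroxy-3-[(4-methoxybenzyl)oxy]cyclohexan-1-one | O[C@@H]1CC(=O)[C@@H](OCc2ccccc2)[C@@H](OCc2ccc(OC)cc2)[C@@H]1OCc1ccccc1 | intermediate (key-step product)
14 | (2S,3S,4R,5R)-2,4-bis(benzyloxy)-5-methoxy-3-[(4-methoxybenzyl)oxy]cyclohexan-1-one | CO[C@@H]1CC(=O)[C@@H](OCc2ccccc2)[C@@H](OCc2ccc(OC)cc2)[C@@H]1OCc1ccccc1 | intermediate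
15 | potassium C2=C3 enolate of 14 | CO[C@@H]1C=C([O-])[C@@H](OCc2ccccc2)[C@@H](OCc2ccc(OC)cc2)[C@@H]1OCc1ccccc1.[K+] | intermediate (not isolated)
16 | (3R,4R,5S,6S)-4,6-bis(benzyloxy)-3-methoxy-5-[(4-methoxybenzyl)oxy]cyclohex-1-en-1-yl trifluoromethanesulfonate | CO[C@@H]1C=C(OS(=O)(=O)C(F)(F)F)[C@@H](OCc2ccccc2)[C@@H](OCc2ccc(OC)cc2)[C@@H]1OCc1ccccc1 | intermediate
17 | methyl (3R,4R,5R,6R)-4,6-bis(benzyloxy)-3-methoxy-5-[(4-methoxybenzyl)oxy]cyclohex-1-ene-1-carboxylate | CO[C@@H]1C=C(C(=O)OC)[C@@H](OCc2ccccc2)[C@@H](OCc2ccc(OC)cc2)[C@@H]1OCc1ccccc1 | intermediate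
18 | methyl (3R,4S,5R,6R)-4,6-bis(benzyloxy)-5-hydroxy-3-methoxycyclohex-1-ene-1-carboxylate | CO[C@@H]1C=C(C(=O)OC)[C@@H](OCc2ccccc2)[C@@H](O)[C@@H]1OCc1ccccc1 | intermediate
19 | (1R,2R,5R,6S)-2,6-bis(benzyloxy)-3-(hydroxymethyl)-5-methoxycyclohex-3-en-1-ol | CO[C@@H]1C=C(CO)[C@@H](OCc2ccccc2)[C@@H](O)[C@@H]1OCc1ccccc1 | intermediate
20 | benzoyl chloride | O=C(Cl)c1ccccc1 | starting material
21 | [(3R,4R,5R,6R)-5-(benzoyloxy)-4,6-bis(benzyloxy)-3-methoxycyclohex-1-en-1-yl]methyl benzoate | CO[C@@H]1C=C(COC(=O)c2ccccc2)[C@@H](OCc2ccccc2)[C@@H](OC(=O)c2ccccc2)[C@@H]1OCc1ccccc1 | intermediate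
22 | [(3R,4R,5R,6R)-5-(benzoyloxy)-4,6-dihydroxy-3-methoxycyclohex-1-en-1-yl]methyl benzoate | CO[C@@H]1C=C(COC(=O)c2ccccc2)[C@@H](O)[C@@H](OC(=O)c2ccccc2)[C@@H]1O | target

## Step count

Total: 14 steps. Longest linear sequence: 14 steps (1 to 22); compounds 4, 6 and 20 are bought.

## Steps most likely to fail

**Step 9 (enol triflate).** The C2 enolate may expel the C1 methoxide by E1cB, since the C1–OMe bond can lie axial and parallel to the enolate π system, or deprotonation may occur on the C4 side. The fallback sets out from 14 and comes back at 19, and it avoids any enolate. Ketone 14 is methylenated without base with Cp2TiMe2 in toluene at 65 °C (Petasis methylenation) to the exocyclic methylene compound F1. Dihydroxylation with OsO4 (cat.) and N-methylmorpholine N-oxide in aqueous acetone gives the tertiary/primary 1,2-diol F2, whose C3 configuration need not be controlled. The primary hydroxyl is silylated with TBSCl and imidazole in DMF to the silyl ether F3. Dehydration with SOCl2 in pyridine at 0 °C should take place toward the C2 methylene: the chlorosulfite undergoes anti elimination, the C4 hydrogen sits on an alkoxy-bearing carbon, and loss of a C7 hydrogen would give an enol ether. This gives the cyclohexene silyl ether F4. DDQ then removes the PMB group to give the C5 alcohol F5, and HF·pyridine in THF frees the primary hydroxyl to give diol 19.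

**Step 7 (carbocyclization).** Facial selectivity in the aldol closure may be poor, so that part of the material becomes the C1 epimer with the hydroxyl cis to the C5 oxygen. The fallback sets out from 10 and comes back at 17; it sets C1 by an SN2 inversion in place of the aldol. The C1-epimeric ketol F6 formed in the same reaction is silylated with TESOTf and 2,6-lutidine to the TES ether F7. This is carried through the conditions of steps 9 and 10 to the enol triflate F8 and the methyl enoate F9, and desilylated with HF·pyridine to the allylic alcohol F10. A Mitsunobu reaction with 4-nitrobenzoic acid, PPh3 and diisopropyl azodicarboxylate inverts C1 and gives the 4-nitrobenzoate F11. Methanolysis with K2CO3 in MeOH at 0 °C gives the C1-inverted allylic alcohol F12, which is methylated with Me3OBF4 and proton sponge to enoate 17.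

**Step 14 (debenzylation).** The Lewis acid may ionise the allylic C–O bonds (C1–OMe, C7–OBz, C4–OBn), or the C5 benzoate may migrate on work-up. The fallback sets out from 21 and comes back at 22 without a new compound. The benzyl ethers are cleaved oxidatively with DDQ in wet CH2Cl2 under visible-light irradiation (525 nm), which proceeds by benzylic hydrogen abstraction and hydrolysis of the oxocarbenium ion and needs no Lewis acid.

## Further compounds

F1 | step 9 | 2,4-bis(benzyloxy)-5-methoxy-3-[(4-methoxybenzyl)oxy]-1-methylidenecyclohexane, ring stereocentres as in 14 | CO[C@@H]1CC(=C)[C@@H](OCc2ccccc2)[C@@H](OCc2ccc(OC)cc2)[C@@H]1OCc1ccccc1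
F2 | step 9 | 2,4-bis(benzyloxy)-1-(hydroxymethyl)-5-methoxy-3-[(4-methoxybenzyl)oxy]cyclohexan-1-ol, C1 of this name not defined | CO[C@@H]1CC(O)(CO)[C@@H](OCc2ccccc2)[C@@H](OCc2ccc(OC)cc2)[C@@H]1OCc1ccccc1
F3 | step 9 | primary TBS ether of F2 | CO[C@@H]1CC(O)(CO[Si](C)(C)C(C)(C)C)[C@@H](OCc2ccccc2)[C@@H](OCc2ccc(OC)cc2)[C@@H]1OCc1ccccc1
F4 | step 9 | C2=C3 cyclohexene with C7–OTBS, C5–OPMB, C4/C6–OBn and C1–OMe | CO[C@@H]1C=C(CO[Si](C)(C)C(C)(C)C)[C@@H](OCc2ccccc2)[C@@H](OCc2ccc(OC)cc2)[C@@H]1OCc1ccccc1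
F5 | step 9 | C5 alcohol from F4 (C7–OTBS kept) | CO[C@@H]1C=C(CO[Si](C)(C)C(C)(C)C)[C@@H](OCc2ccccc2)[C@@H](O)[C@@H]1OCc1ccccc1
F6 | step 7 | (2S,3S,4R,5S)-2,4-bis(benzyloxy)-5-hydroxy-3-[(4-methoxybenzyl)oxy]cyclohexan-1-one, C1 epimer of 13 | O[C@H]1CC(=O)[C@@H](OCc2ccccc2)[C@@H](OCc2ccc(OC)cc2)[C@@H]1OCc1ccccc1
F7 | step 7 | triethylsilyl ether of F6 | CC[Si](CC)(CC)O[C@H]1CC(=O)[C@@H](OCc2ccccc2)[C@@H](OCc2ccc(OC)cc2)[C@@H]1OCc1ccccc1
F8 | step 7 | C2=C3 enol triflate of F7 | CC[Si](CC)(CC)O[C@H]1C=C(OS(=O)(=O)C(F)(F)F)[C@@H](OCc2ccccc2)[C@@H](OCc2ccc(OC)cc2)[C@@H]1OCc1ccccc1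
F9 | step 7 | methyl enoate from F8 (C1-epimeric OTES analogue of 17) | CC[Si](CC)(CC)O[C@H]1C=C(C(=O)OC)[C@@H](OCc2ccccc2)[C@@H](OCc2ccc(OC)cc2)[C@@H]1OCc1ccccc1
F10 | step 7 | C1-epimeric allylic alcohol from F9 | O[C@H]1C=C(C(=O)OC)[C@@H](OCc2ccccc2)[C@@H](OCc2ccc(OC)cc2)[C@@H]1OCc1ccccc1
F11 | step 7 | C1-inverted 4-nitrobenzoate | O=C(O[C@@H]1C=C(C(=O)OC)[C@@H](OCc2ccccc2)[C@@H](OCc2ccc(OC)cc2)[C@@H]1OCc1ccccc1)c1ccc(cc1)[N+](=O)[O-]
F12 | step 7 | allylic alcohol with the C1 configuration of the target (O-demethyl 17) | O[C@@H]1C=C(C(=O)OC)[C@@H](OCc2ccccc2)[C@@H](OCc2ccc(OC)cc2)[C@@H]1OCc1ccccc1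
F0 | step 14 | none | none
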